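**Plan**
- Cuts, latest first: N-CH3 back to N-Boc, C8-OH to C8-OBn and C1'-H to C1'-OH. Next come the three bonds C3'-C4', C1'-C2' and C1'-C8a' of the methyl-bearing naphthalene ring, then the biaryl bond C5-C8', and last C1-CH3/C1=N and C3-C4 of the heterocycle.
- Enabling feature (naphthalene locants primed): ring C1'-C2'-C3'-C4'-C4a'-C8a' carries OMe on C4' and CH3 on C2'. That is what a methoxycarbene carbon (C4'), propyne (C3', C2'-CH3) and one CO (C1') deliver. The C5' methoxy group leaves C8a' as the only ortho carbon open for closure. C8' lies meta to the carbene carbon, so the aryl ring joined to C5 still has two ortho hydrogens when the biaryl bond is made.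
- Forward order: the benzene ring of the isoquinoline is bought and the nitrogen ring is closed on it. C5 is brominated, borylated and coupled at the iodide of 2-bromo-4-iodoanisole. The remaining bromide becomes the chromium carbene, and the second naphthalene ring closes last, which is when the axis becomes hindered.
- The 6-OMe/8-O-benzyl pattern comes from 2,4-dihydroxy-6-methylbenzaldehyde, whose hydrogen-bonded 2-OH is alkylated only after the 4-OH. Its CHO carbon becomes C1 and its methyl carbon becomes C4.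
- Stereochemistry: C3 (R) comes from adding the benzylic lithium compound to the (S)-tert-butanesulfinyl imine of acetaldehyde. C1 (R) comes from C3 by trans-selective AlMe3/LiAlH4 reduction of the cyclic imine.

Key step: step 13

Assumption: the SMILES fixes only C1 and C3 (both R, methyl groups trans) and leaves open the C5-C8' axis, which stops rotating once the naphthalene is complete; both atropo-diastereomers formed in the key step therefore fit the structure and are parted by chromatography after that step or at the end.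

Step 1
Reactants: 1 2,4-dihydroxy-6-methylbenzaldehyde
Product: 2 2-hydroxy-4-methoxy-6-methylbenzaldehyde
Conditions: MeI (1 equiv), K2CO3 (1 equiv), acetone, rt to 40 °C
Reagents that add atoms: iodomethane, CI
Why: Williamson ether synthesis in which the 2-OH, locked in a hydrogen bond to the aldehyde oxygen, stays behind while one equivalent of MeI alkylates the free 4-OH, the oxygen that becomes the C6 methoxy group.

Step 2
Reactants: 2 2-hydroxy-4-methoxy-6-methylbenzaldehyde
Product: 3 2-(benzyloxy)-4-methoxy-6-methylbenzaldehyde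
Conditions: BnBr, K2CO3, DMF, 60 °C
Reagents that add atoms: benzyl bromide, BrCc1ccccc1
Why: Williamson ether synthesis under more forcing conditions caps the chelated phenol as a benzyl ether, which tolerates the amide bases, organolithiums, hydrides and palladium couplings ahead and leaves by hydrogenolysis at the end.

Step 3
Reactants: 3 2-(benzyloxy)-4-methoxy-6-methylbenzaldehyde
Product: 4 2-(benzyloxy)-4-methoxy-6-methylbenzonitrile
Conditions: I2, aq NH3, THF, rt
Reagents that add atoms: ammonia, N
Why: Oxidative aldehyde-to-nitrile conversion, in which the aldimine formed with ammonia is N-iodinated and loses HI, leaves aryl ethers untouched and turns the future C1 into a group that acidifies the ortho methyl group and later accepts MeLi once only.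

Step 4
Reactants: 5 (S)-2-methylpropane-2-sulfinamide; 6 acetaldehyde
Product: 7 (S,E)-N-ethylidene-2-methylpropane-2-sulfinamide
Conditions: CuSO4 (anhydrous), CH2Cl2, rt
Reagents that add atoms: none
Why: Dehydrative condensation of a sulfinamide with an aldehyde over a Lewis-acidic drying agent gives the E aldimine and does not touch the sulfur stereocentre.

Step 5
Reactants: 4 2-(benzyloxy)-4-methoxy-6-methylbenzonitrile; 7 (S,E)-N-ethylidene-2-methylpropane-2-sulfinamide
Product: 9 (S)-N-{(2R)-1-[3-(benzyloxy)-2-cyano-5-methoxyphenyl]propan-2-yl}-2-methylpropane-2-sulfinamide, via laterally lithiated nitrile 8 (not isolated)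
Conditions: LiN(i-Pr)2, THF, -78 °C; then 7, -78 °C; aq NH4Cl
Reagents that add atoms: none
Why: Lateral lithiation of an o-tolunitrile and 1,2-addition to an N-sulfinyl aldimine form C3-C4, and in THF the lithium benzyl anion is expected to react through the open transition state on the imine face that the tert-butyl group of the s-cis (S)-sulfinyl imine leaves free, which makes C3 R, any minor diastereomer being removable by chromatography.

Step 6
Reactants: 9 (S)-N-{(2R)-1-[3-(benzyloxy)-2-cyano-5-methoxyphenyl]propan-2-yl}-2-methylpropane-2-sulfinamide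
Product: 11 (3R)-8-(benzyloxy)-6-methoxy-1,3-dimethyl-3,4-dihydroisoquinoline, via methyl ketimine 10 (not isolated)
Conditions: MeLi (3 equiv), THF, -78 to 0 °C; then HCl, MeOH, rt; aq NaOH
Reagents that add atoms: methyllithium, [Li]C
Why: Single addition of MeLi to the nitrile gives the metallated ketimine, and acid methanolysis of the N-S bond frees the primary amine, which displaces ammonia from the ketimine carbon (transimination) and closes the six-membered cyclic imine without touching C3.

Step 7
Reactants: 11 (3R)-8-(benzyloxy)-6-methoxy-1,3-dimethyl-3,4-dihydroisoquinoline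
Product: 12 (1R,3R)-8-(benzyloxy)-6-methoxy-1,3-dimethyl-1,2,3,4-tetrahydroisoquinoline
Conditions: AlMe3, LiAlH4, THF, -78 to 0 °C; then H2O
Reagents that add atoms: none
Why: Lewis-acid-modified hydride reduction of a cyclic imine: AlMe3 on nitrogen pushes the C3 methyl group into the pseudo-axial position, and hydride then enters C1 along the stereoelectronically favoured axial line on the same face as that methyl group, so the C1 methyl group ends up trans to it (1R).

Step 8
Reactants: 12 (1R,3R)-8-(benzyloxy)-6-methoxy-1,3-dimethyl-1,2,3,4-tetrahydroisoquinoline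
Product: 13 tert-butyl (1R,3R)-8-(benzyloxy)-6-methoxy-1,3-dimethyl-3,4-dihydroisoquinoline-2(1H)-carboxylate
Conditions: Boc2O, THF, 60 °C
Reagents that add atoms: di-tert-butyl dicarbonate, CC(C)(C)OC(=O)OC(=O)OC(C)(C)C
Why: Carbamate formation removes the nucleophilicity of nitrogen, which would otherwise be methylated by Me3OBF4 or bind chromium, gives a group that withstands organolithiums at low temperature, and stores the carbon of the later N-methyl group.

Step 9
Reactants: 13 tert-butyl (1R,3R)-8-(benzyloxy)-6-methoxy-1,3-dimethyl-3,4-dihydroisoquinoline-2(1H)-carboxylate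
Product: 14 tert-butyl (1R,3R)-8-(benzyloxy)-5-bromo-6-methoxy-1,3-dimethyl-3,4-dihydroisoquinoline-2(1H)-carboxylate
Conditions: NBS, MeCN, 0 °C to rt, dark
Reagents that add atoms: N-bromosuccinimide, O=C1CCC(=O)N1Br
Why: Electrophilic aromatic bromination goes to C5, para to the benzyloxy and ortho to the methoxy group, because the only other free position C7 is wedged between two alkoxy groups.

Step 10
Reactants: 14 tert-butyl (1R,3R)-8-(benzyloxy)-5-bromo-6-methoxy-1,3-dimethyl-3,4-dihydroisoquinoline-2(1H)-carboxylate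
Product: 15 tert-butyl (1R,3R)-8-(benzyloxy)-6-methoxy-1,3-dimethyl-5-(4,4,5,5-tetramethyl-1,3,2-dioxaborolan-2-yl)-3,4-dihydroisoquinoline-2(1H)-carboxylate
Conditions: B2pin2, Pd2(dba)3, XPhos, KOAc, 1,4-dioxane, 100 °C
Reagents that add atoms: bis(pinacolato)diboron, CC1(C)OB(OC1(C)C)B1OC(C)(C)C(C)(C)O1
Why: Miyaura borylation with a bulky electron-rich biarylphosphine, the ligand type that handles electron-rich aryl bromides bearing two ortho substituents, while KOAc is too weak a base to trigger homocoupling.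

Step 11
Reactants: 15 tert-butyl (1R,3R)-8-(benzyloxy)-6-methoxy-1,3-dimethyl-5-(4,4,5,5-tetramethyl-1,3,2-dioxaborolan-2-yl)-3,4-dihydroisoquinoline-2(1H)-carboxylate; 16 2-bromo-4-iodoanisole
Product: 17 tert-butyl (1R,3R)-8-(benzyloxy)-5-(3-bromo-4-methoxyphenyl)-6-methoxy-1,3-dimethyl-3,4-dihydroisoquinoline-2(1H)-carboxylate
Conditions: 16 (1.5 equiv), Pd(PPh3)4, K3PO4, DME/H2O, 80 °C
Reagents that add atoms: none
Why: Suzuki-Miyaura coupling in which zerovalent palladium inserts into the C-I bond far faster than into the C-Br bond, and in which the halide partner has no ortho substituent, so that only the boronate side is hindered.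

Step 12
Reactants: 17 tert-butyl (1R,3R)-8-(benzyloxy)-5-(3-bromo-4-methoxyphenyl)-6-methoxy-1,3-dimethyl-3,4-dihydroisoquinoline-2(1H)-carboxylate; 18 chromium hexacarbonyl Cr(CO)6
Product: 21 pentacarbonyl[{5-[(1R,3R)-8-(benzyloxy)-2-(tert-butoxycarbonyl)-6-methoxy-1,3-dimethyl-1,2,3,4-tetrahydroisoquinolin-5-yl]-2-methoxyphenyl}(methoxy)carbene]chromium, via aryllithium 19 (not isolated), via lithium acylchromate 20 (not isolated)
Conditions: t-BuLi (2.1 equiv), Et2O/THF, -78 °C; Cr(CO)6, -78 °C to rt; evaporate; Me3OBF4, CH2Cl2, 0 °C to rt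
Reagents that add atoms: trimethyloxonium tetrafluoroborate, C[O+](C)C.F[B-](F)(F)F
Why: Fischer carbene synthesis, in which bromine-lithium exchange with t-BuLi at -78 °C is faster than any attack on the hindered Boc group, the aryllithium adds to a CO ligand of Cr(CO)6, and the hard methylating agent alkylates the acylate oxygen while the carbamate nitrogen stays inert.

Step 13
Reactants: 21 pentacarbonyl[{5-[(1R,3R)-8-(benzyloxy)-2-(tert-butoxycarbonyl)-6-methoxy-1,3-dimethyl-1,2,3,4-tetrahydroisoquinolin-5-yl]-2-methoxyphenyl}(methoxy)carbene]chromium; 22 propyne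
Product: 24 tert-butyl (1R,3R)-8-(benzyloxy)-5-(8-hydroxy-4,5-dimethoxy-7-methylnaphthalen-1-yl)-6-methoxy-1,3-dimethyl-3,4-dihydroisoquinoline-2(1H)-carboxylate, via tricarbonylchromium naphthol complex 23 (not isolated)
Conditions: propyne (excess, condensed in), THF, sealed tube, argon, 55 °C; then air, CH2Cl2, rt
Reagents that add atoms: none
Why: This is a Dötz benzannulation of an aryl(methoxy)carbene complex of zerovalent chromium with a terminal alkyne, the closest known cases being 2-methoxyphenyl and 2,5-dimethoxyphenyl complexes, the latter also closing next to a peri substituent. Loss of one CO, eased by transient chelation of the C5' methoxy oxygen to chromium, lets propyne bind and insert into the Cr=C bond (C3'-C4'), a CO ligand migrates to the new vinylcarbene carbon (C1'-C2') to give a chromium-bound vinylketene, and this closes onto C8a' (C1'-C8a'). The one ring formed, the six-membered carbocycle C1'-C2'-C3'-C4'-C4a'-C8a', thus arises by 6π electrocyclisation of the aryl vinylketene followed by tautomerisation of the cyclohexadienone to naphthol complex 23, from which air strips the Cr(CO)3 unit. No stereocentre is created, but ring closure turns the freely rotating C5-C8' bond into a hindered axis, so two atropo-diastereomers are expected, biased at most weakly by C1 and C3. Three selectivities are needed: alkyne orientation, secured by the steric rule that places the larger alkyne substituent (CH3 rather than H) beside the CO-derived carbon; site of closure, secured because the other ortho carbon C5' bears methoxy; and CO uptake over five-ring formation, favoured by chromium, the methoxy donor, THF and a high propyne concentration.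

Step 14
Reactants: 24 tert-butyl (1R,3R)-8-(benzyloxy)-5-(8-hydroxy-4,5-dimethoxy-7-methylnaphthalen-1-yl)-6-methoxy-1,3-dimethyl-3,4-dihydroisoquinoline-2(1H)-carboxylate
Product: 25 tert-butyl (1R,3R)-8-(benzyloxy)-5-{4,5-dimethoxy-7-methyl-8-[(trifluoromethanesulfonyl)oxy]naphthalen-1-yl}-6-methoxy-1,3-dimethyl-3,4-dihydroisoquinoline-2(1H)-carboxylate
Conditions: Tf2O, pyridine, CH2Cl2, 0 °C
Reagents that add atoms: trifluoromethanesulfonic anhydride, O=S(=O)(OS(=O)(=O)C(F)(F)F)C(F)(F)F
Why: O-Sulfonylation of the naphthol, whose oxygen still projects out of the peri pocket, activates the C1'-O bond and at the same time ends the air sensitivity of the 4-methoxy-1-naphthol.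

Step 15
Reactants: 25 tert-butyl (1R,3R)-8-(benzyloxy)-5-{4,5-dimethoxy-7-methyl-8-[(trifluoromethanesulfonyl)oxy]naphthalen-1-yl}-6-methoxy-1,3-dimethyl-3,4-dihydroisoquinoline-2(1H)-carboxylate
Product: 26 tert-butyl (1R,3R)-8-(benzyloxy)-5-(4,5-dimethoxy-7-methylnaphthalen-1-yl)-6-methoxy-1,3-dimethyl-3,4-dihydroisoquinoline-2(1H)-carboxylate
Conditions: Pd(OAc)2, dppf, HCO2H, Et3N, DMF, 90 °C
Reagents that add atoms: none
Why: Palladium-catalysed formate reduction of an aryl triflate (oxidative addition, triflate-formate exchange, loss of CO2, C-H reductive elimination) delivers hydride, the smallest possible partner for the crowded C1' position, and leaves benzyl ether, Boc group and aryl methyl ethers alone.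

Step 16
Reactants: 26 tert-butyl (1R,3R)-8-(benzyloxy)-5-(4,5-dimethoxy-7-methylnaphthalen-1-yl)-6-methoxy-1,3-dimethyl-3,4-dihydroisoquinoline-2(1H)-carboxylate
Product: 27 (1R,3R)-8-(benzyloxy)-5-(4,5-dimethoxy-7-methylnaphthalen-1-yl)-6-methoxy-1,2,3-trimethyl-1,2,3,4-tetrahydroisoquinoline
Conditions: LiAlH4, THF, reflux; then H2O
Reagents that add atoms: none
Why: LiAlH4 reduction of a carbamate runs through the formamide and iminium stages to the N-methyl amine, expels tert-butoxide and touches neither the aryl ethers nor C1 and C3.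

Step 17
Reactants: 27 (1R,3R)-8-(benzyloxy)-5-(4,5-dimethoxy-7-methylnaphthalen-1-yl)-6-methoxy-1,2,3-trimethyl-1,2,3,4-tetrahydroisoquinoline
Product: 28 ancistrocongoline B, (1R,3R)-5-(4,5-dimethoxy-7-methylnaphthalen-1-yl)-6-methoxy-1,2,3-trimethyl-1,2,3,4-tetrahydroisoquinolin-8-ol
Conditions: H2 (1 atm), 10% Pd/C, MeOH, rt
Reagents that add atoms: none
Why: Catalytic hydrogenolysis cleaves the benzylic C-O bond of the aryl benzyl ether under conditions that reduce neither the naphthalene nor the ring C1-N bond, and gives the free C8 phenol.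

**Compound list**
1 | 2,4-dihydroxy-6-methylbenzaldehyde | Cc1cc(O)cc(O)c1C=O | starting material
2 | 2-hydroxy-4-methoxy-6-methylbenzaldehyde | COc1cc(C)c(C=O)c(O)c1 | intermediate
3 | 2-(benzyloxy)-4-methoxy-6-methylbenzaldehyde | COc1cc(C)c(C=O)c(OCc2ccccc2)c1 | intermediate
4 | 2-(benzyloxy)-4-methoxy-6-methylbenzonitrile | COc1cc(C)c(C#N)c(OCc2ccccc2)c1 | intermediate
5 | (S)-2-methylpropane-2-sulfinamide | CC(C)(C)[S@](=O)N | starting material
6 | acetaldehyde | CC=O | starting material
7 | (S,E)-N-ethylidene-2-methylpropane-2-sulfinamide | CC(C)(C)[S@](=O)/N=C/C | intermediate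
8 | [3-(benzyloxy)-2-cyano-5-methoxybenzyl]lithium | [Li]Cc1cc(OC)cc(OCc2ccccc2)c1C#N | intermediate
9 | (S)-N-{(2R)-1-[3-(benzyloxy)-2-cyano-5-methoxyphenyl]propan-2-yl}-2-methylpropane-2-sulfinamide | N#Cc1c(OCc2ccccc2)cc(OC)cc1C[C@@H](C)N[S@@](=O)C(C)(C)C | intermediate
10 | (S)-N-{(2R)-1-[3-(benzyloxy)-2-(1-iminoethyl)-5-methoxyphenyl]propan-2-yl}-2-methylpropane-2-sulfinamide (present as its lithium salt before the acid is added) | CC(=N)c1c(OCc2ccccc2)cc(OC)cc1C[C@@H](C)N[S@@](=O)C(C)(C)C | intermediate
11 | (3R)-8-(benzyloxy)-6-methoxy-1,3-dimethyl-3,4-dihydroisoquinoline | CC1=N[C@H](C)Cc2cc(OC)cc(OCc3ccccc3)c12 | intermediate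
12 | (1R,3R)-8-(benzyloxy)-6-methoxy-1,3-dimethyl-1,2,3,4-tetrahydroisoquinoline | COc1cc(OCc3ccccc3)c2c(c1)C[C@@H](C)N[C@@H]2C | intermediate
13 | tert-butyl (1R,3R)-8-(benzyloxy)-6-methoxy-1,3-dimethyl-3,4-dihydroisoquinoline-2(1H)-carboxylate | COc1cc(OCc3ccccc3)c2c(c1)C[C@@H](C)N(C(=O)OC(C)(C)C)[C@@H]2C | intermediate
14 | tert-butyl (1R,3R)-8-(benzyloxy)-5-bromo-6-methoxy-1,3-dimethyl-3,4-dihydroisoquinoline-2(1H)-carboxylate | COc1cc(OCc3ccccc3)c2c(c1Br)C[C@@H](C)N(C(=O)OC(C)(C)C)[C@@H]2C | intermediate
15 | tert-butyl (1R,3R)-8-(benzyloxy)-6-methoxy-1,3-dimethyl-5-(4,4,5,5-tetramethyl-1,3,2-dioxaborolan-2-yl)-3,4-dihydroisoquinoline-2(1H)-carboxylate | COc1cc(OCc3ccccc3)c2c(c1B4OC(C)(C)C(C)(C)O4)C[C@@H](C)N(C(=O)OC(C)(C)C)[C@@H]2C | intermediate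
16 | 2-bromo-4-iodoanisole | COc1ccc(I)cc1Br | starting material
17 | tert-butyl (1R,3R)-8-(benzyloxy)-5-(3-bromo-4-methoxyphenyl)-6-methoxy-1,3-dimethyl-3,4-dihydroisoquinoline-2(1H)-carboxylate | COc1cc(OCc3ccccc3)c2c(c1-c4ccc(OC)c(Br)c4)C[C@@H](C)N(C(=O)OC(C)(C)C)[C@@H]2C | intermediate
18 | chromium hexacarbonyl Cr(CO)6 | O=C=[Cr](=C=O)(=C=O)(=C=O)(=C=O)=C=O | starting material
19 | aryllithium from 17 (lithium in place of bromine) | [Li]c1cc(-c2c(OC)cc(OCc3ccccc3)c3c2C[C@@H](C)N(C(=O)OC(C)(C)C)[C@@H]3C)ccc1OC | intermediate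
20 | lithium aroylpentacarbonylchromate from 19 and Cr(CO)6 | [Li+].[O-]C(=[Cr](=C=O)(=C=O)(=C=O)(=C=O)=C=O)c1cc(-c2c(OC)cc(OCc3ccccc3)c3c2C[C@@H](C)N(C(=O)OC(C)(C)C)[C@@H]3C)ccc1OC | intermediate
21 | pentacarbonyl[{5-[(1R,3R)-8-(benzyloxy)-2-(tert-butoxycarbonyl)-6-methoxy-1,3-dimethyl-1,2,3,4-tetrahydroisoquinolin-5-yl]-2-methoxyphenyl}(methoxy)carbene]chromium | COC(=[Cr](=C=O)(=C=O)(=C=O)(=C=O)=C=O)c1cc(-c2c(OC)cc(OCc3ccccc3)c3c2C[C@@H](C)N(C(=O)OC(C)(C)C)[C@@H]3C)ccc1OC | intermediate
22 | propyne | CC#C | starting material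
23 | η6-tricarbonylchromium complex of naphthol 24, metal on the new ring (written as two parts) | COc1cc(C)c(O)c2c(-c3c(OC)cc(OCc4ccccc4)c4c3C[C@@H](C)N(C(=O)OC(C)(C)C)[C@@H]4C)ccc(OC)c12.O=C=[Cr](=C=O)=C=O | intermediate
24 | tert-butyl (1R,3R)-8-(benzyloxy)-5-(8-hydroxy-4,5-dimethoxy-7-methylnaphthalen-1-yl)-6-methoxy-1,3-dimethyl-3,4-dihydroisoquinoline-2(1H)-carboxylate | COc1cc(C)c(O)c2c(-c3c(OC)cc(OCc4ccccc4)c4c3C[C@@H](C)N(C(=O)OC(C)(C)C)[C@@H]4C)ccc(OC)c12 | intermediate
25 | tert-butyl (1R,3R)-8-(benzyloxy)-5-{4,5-dimethoxy-7-methyl-8-[(trifluoromethanesulfonyl)oxy]naphthalen-1-yl}-6-methoxy-1,3-dimethyl-3,4-dihydroisoquinoline-2(1H)-carboxylate | COc1cc(C)c(OS(=O)(=O)C(F)(F)F)c2c(-c3c(OC)cc(OCc4ccccc4)c4c3C[C@@H](C)N(C(=O)OC(C)(C)C)[C@@H]4C)ccc(OC)c12 | intermediate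
26 | tert-butyl (1R,3R)-8-(benzyloxy)-5-(4,5-dimethoxy-7-methylnaphthalen-1-yl)-6-methoxy-1,3-dimethyl-3,4-dihydroisoquinoline-2(1H)-carboxylate | COc1cc(OCc3ccccc3)c2c(c1-c4ccc(OC)c5c(OC)cc(C)cc45)C[C@@H](C)N(C(=O)OC(C)(C)C)[C@@H]2C | intermediate
27 | (1R,3R)-8-(benzyloxy)-5-(4,5-dimethoxy-7-methylnaphthalen-1-yl)-6-methoxy-1,2,3-trimethyl-1,2,3,4-tetrahydroisoquinoline | COc1cc(OCc3ccccc3)c2c(c1-c4ccc(OC)c5c(OC)cc(C)cc45)C[C@@H](C)N(C)[C@@H]2C | intermediate
28 | ancistrocongoline B | COc1cc(O)c2c(c1-c1ccc(OC)c3c(OC)cc(C)cc13)C[C@@H](C)N(C)[C@@H]2C | target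

Total step count: 17. Longest linear sequence: 16 (steps 1-3 and 5-17).

**The three steps most likely to fail**

Step 13. The vinylketene has to close onto C8a' right beside the twisted isoquinoline ring. If that closure is slowed, cyclisation without CO uptake, four-ring closure of the ketene or oligomerisation of propyne may consume the complex. The fallback sets out from boronate 15 and returns at 26. It runs the benzannulation on a small arene and builds the axis afterwards by cross-coupling. Commercial 2-bromo-4-chloroanisole (COc1ccc(Cl)cc1Br) is taken through t-BuLi, Cr(CO)6 and Me3OBF4 to pentacarbonyl[(5-chloro-2-methoxyphenyl)(methoxy)carbene]chromium F1. Propyne in THF at 55 °C followed by air gives 8-chloro-4,5-dimethoxy-2-methylnaphthalen-1-ol F2, where the peri neighbour is now only chlorine. Tf2O and pyridine give 8-chloro-4,5-dimethoxy-2-methylnaphthalen-1-yl trifluoromethanesulfonate F3. Pd(OAc)2, dppf, HCO2H and Et3N reduce the triflate and leave the chloride, giving 1-chloro-4,5-dimethoxy-7-methylnaphthalene F4. A Suzuki-Miyaura coupling for hindered partners (Pd2(dba)3, SPhos, K3PO4, toluene/H2O, 100 °C) then joins this chloride to 15 and gives 26.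

Step 15. Zerovalent palladium must insert into the C1'-O bond, which lies between the C2' methyl group and the peri isoquinoline ring. This may be too slow, and S-O cleavage back to the naphthol may win. The fallback sets out from naphthol 24 and returns at 26. It deoxygenates by electron transfer, which needs no metal insertion at C1'. Phosphorylation of 24 (NaH, ClP(O)(OEt)2, THF) gives tert-butyl (1R,3R)-8-(benzyloxy)-5-{8-[(diethoxyphosphoryl)oxy]-4,5-dimethoxy-7-methylnaphthalen-1-yl}-6-methoxy-1,3-dimethyl-3,4-dihydroisoquinoline-2(1H)-carboxylate F5. Two electron equivalents of LiC10H8 (lithium naphthalenide) in THF at -78 °C should place an electron in the naphthalene π system. The radical anion expels diethyl phosphate, and the aryl anion is protonated on quenching to give 26. The benzyl ether is expected to react only at higher temperature.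

Step 12. t-BuLi or the aryllithium may attack the Boc carbonyl or remove a benzylic proton during warming with the poorly soluble Cr(CO)6, and the acylate may be methylated incompletely. The fallback sets out from boronate 15 and returns at 21. It reaches the acylchromate from the electrophilic side and so avoids any organolithium. Coupling of 15 with commercial methyl 5-iodo-2-methoxybenzoate (COC(=O)c1cc(I)ccc1OC) under the conditions of step 11 gives tert-butyl (1R,3R)-8-(benzyloxy)-6-methoxy-5-[4-methoxy-3-(methoxycarbonyl)phenyl]-1,3-dimethyl-3,4-dihydroisoquinoline-2(1H)-carboxylate F6. LiOH in THF/MeOH/H2O gives 5-[(1R,3R)-8-(benzyloxy)-2-(tert-butoxycarbonyl)-6-methoxy-1,3-dimethyl-1,2,3,4-tetrahydroisoquinolin-5-yl]-2-methoxybenzoic acid F7. The neutral chlorinating agent 1-chloro-N,N,2-trimethylprop-1-en-1-amine in CH2Cl2 gives the corresponding 2-methoxybenzoyl chloride F8. K2Cr(CO)5, made from Cr(CO)6 and KC8 in THF at -78 °C, is acylated by the acid chloride to potassium aroylpentacarbonylchromate F9. Me3OBF4 then converts this salt into 21.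

**Further compounds**
F1 | step 13 | pentacarbonyl[(5-chloro-2-methoxyphenyl)(methoxy)carbene]chromium | COC(=[Cr](=C=O)(=C=O)(=C=O)(=C=O)=C=O)c1cc(Cl)ccc1OC
F2 | step 13 | 8-chloro-4,5-dimethoxy-2-methylnaphthalen-1-ol | COc1cc(C)c(O)c2c(Cl)ccc(OC)c12
F3 | step 13 | 8-chloro-4,5-dimethoxy-2-methylnaphthalen-1-yl trifluoromethanesulfonate | COc1cc(C)c(OS(=O)(=O)C(F)(F)F)c2c(Cl)ccc(OC)c12
F4 | step 13 | 1-chloro-4,5-dimethoxy-7-methylnaphthalene | COc1cc(C)cc2c(Cl)ccc(OC)c12
F5 | step 15 | tert-butyl (1R,3R)-8-(benzyloxy)-5-{8-[(diethoxyphosphoryl)oxy]-4,5-dimethoxy-7-methylnaphthalen-1-yl}-6-methoxy-1,3-dimethyl-3,4-dihydroisoquinoline-2(1H)-carboxylate | CCOP(=O)(OCC)Oc1c(C)cc(OC)c2c(OC)ccc(-c3c(OC)cc(OCc4ccccc4)c4c3C[C@@H](C)N(C(=O)OC(C)(C)C)[C@@H]4C)c12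
F6 | step 12 | tert-butyl (1R,3R)-8-(benzyloxy)-6-methoxy-5-[4-methoxy-3-(methoxycarbonyl)phenyl]-1,3-dimethyl-3,4-dihydroisoquinoline-2(1H)-carboxylate | COC(=O)c1cc(-c2c(OC)cc(OCc3ccccc3)c3c2C[C@@H](C)N(C(=O)OC(C)(C)C)[C@@H]3C)ccc1OC
F7 | step 12 | 5-[(1R,3R)-8-(benzyloxy)-2-(tert-butoxycarbonyl)-6-methoxy-1,3-dimethyl-1,2,3,4-tetrahydroisoquinolin-5-yl]-2-methoxybenzoic acid | OC(=O)c1cc(-c2c(OC)cc(OCc3ccccc3)c3c2C[C@@H](C)N(C(=O)OC(C)(C)C)[C@@H]3C)ccc1OC
F8 | step 12 | 5-[(1R,3R)-8-(benzyloxy)-2-(tert-butoxycarbonyl)-6-methoxy-1,3-dimethyl-1,2,3,4-tetrahydroisoquinolin-5-yl]-2-methoxybenzoyl chloride | ClC(=O)c1cc(-c2c(OC)cc(OCc3ccccc3)c3c2C[C@@H](C)N(C(=O)OC(C)(C)C)[C@@H]3C)ccc1OC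
F9 | step 12 | potassium aroylpentacarbonylchromate from F8 and K2Cr(CO)5 | [K+].[O-]C(=[Cr](=C=O)(=C=O)(=C=O)(=C=O)=C=O)c1cc(-c2c(OC)cc(OCc3ccccc3)c3c2C[C@@H](C)N(C(=O)OC(C)(C)C)[C@@H]3C)ccc1OC
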